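## Analysis of the target

Target 41 (CNP0211702.1) is a briarane-type diterpenoid. A cyclohexene, ring A (C1, C10, C11, C12, C13=C14), is trans-fused at C1–C10 to a ten-membered carbocycle, ring B (C1 to C10, with the Z trisubstituted C5=C6 alkene). A γ-lactone, ring C (C7–O–C19–C17–C8), is fused to ring B at C7–C8.

There are nine stereocentres. Ring A carries four contiguous ones: the quaternary C1 (C15 methyl), C10 (H trans to the C15 methyl), C11 (C20 methyl cis to the C15 methyl and to the C9 branch) and C12 (butanoyloxy trans to the C20 methyl). Ring B adds C2 (acetoxy, 2R) and C9 (acetoxy, 9R) on either side of the ring fusion. The lactone adds C7, the tertiary carbinol C8 and C17, with H7 trans to the C8 hydroxyl and the C18 methyl cis to it.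

Sensitive groups are the three esters of two kinds, a tertiary β-hydroxy lactone (retro-aldol cleavage, dehydration), an allylic C7–O bond and an allylic butanoate.

The difficulty is the ten-membered ring: seven of its ten carbons are substituted, C1 is quaternary next to C2, and the alkene must be Z. Direct end-to-end closure and Z-selective olefination are both unattractive.

The strategy rests on one feature. C2 and C7 both bear oxygen and face each other 1,6 across ring B. A bond between them divides ring B into two six-membered rings, ring D (C1, C2, C7, C8, C9, C10) and ring E (C2, C3, C4, C5, C6, C7), with C5=C6 inside ring E, where it can only be cis. Ring B can therefore be carried as a rigid cis-fused decalin diol and set free by cutting the C2–C7 bond.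

## Retrosynthetic reasoning

**Lactone, 41 ⇒ 39.** The C8–C17 bond is cut, leaving the O7 ester in place. This is the one disconnection that makes the tertiary carbinol C8 and C17 together and that allows a regiospecific enolate: 39 carries three other enolisable esters, so the enolate must come from the C–Br bond and not from a base. The forward Reformatsky reaction has to set C8 and C17.

**Oxidation pattern, 39 ⇒ 32.** Functional-group changes lead from 39 back through 38, 37, 36 and 35 to alcohol 33 and diketone 32. The C8 ketone comes from the silyl ether, the O2 acetate from the C2 ketone, and the O7 ester from acid bromide 34. The two ketones of 32 are told apart by reactivity: the C7 enone is reduced first and acylated at once, the neopentylic C2 ketone afterwards. Forward, C7 and C2 must be set in the ten-membered ring.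

**Ring B, 32 ⇒ 30.** C2 and C7 are joined again, which turns the 1,6-diketone into the cis-ditertiary diol 30 of a tricycle (rings A, D, E). The cut is made here because the two carbonyl oxygens mark exactly the bond to re-form; the ten-membered ring becomes two six-membered rings, and the Z alkene needs no selective reaction. Forward, the glycol cleavage needs a cis diol and no second vicinal diol.

**C7 and C8 oxygens, 30 ⇒ 27.** The silyl ether of 30 comes from triol 29, whose C7 and C8 hydroxyls are removed together as a syn diol from the C7=C8 alkene of diene 27. Both oxygens then arrive cis to the C2 hydroxyl, which can direct them, so the cis relationship the key step needs is built in. The C9 acetate and the C12 butanoate are already in place in 27 (from 24 via 25 and 26); the butanoate is introduced with inversion at C12.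

**Ring E, 24 ⇒ 23 ⇒ 21 + 22 ⇒ 18 + 19.** C5=C6 is cut by ring-closing metathesis, C6–C7 by cross-coupling of iodide 21 with stannane 22, and C2–C3 by 1,2-addition of the chain from bromide 19 to enone 18. The addition must occur anti to the C15 methyl to set C2.

**Ring D, 18 ⇒ 17 ⇒ 15 ⇒ 14 ⇒ 12 + 13.** The C7 iodide comes from enone 17. The C9 hydroxyl and the C7=C8 alkene of 17 come from the C8=C9 alkene of 15 by epoxidation and base-induced opening, which sets C9. C8=C9 is cut by ring-closing metathesis to allyl ketone 14, made from amide 12 and Grignard reagent 13.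

**Ring A, 12 ⇒ 11 ⇒ 10 ⇒ 9 ⇒ 7 ⇒ 4 + 5 ⇒ 3 ⇒ 1 + 2.** The C12 oxygen and the C13=C14 alkene come from ketone 7 by dehydrogenation and reduction. The C9–C10 bond is cut by conjugate addition of 5 to enone 4, which must set C10 and, on protonation, C11. Enone 4 comes from aldehyde 3 by aldol condensation, and 3 from 1 and 2 by an enantioselective Michael addition that sets C1.

## Alternatives that were turned down

**Alternative 1:** The C1–C10 bond is cut, which unfolds rings A and B into the fourteen-membered enedione A2. Forward, an amidine base would remove a C13 proton, the extended enolate would bond C1 to C10 across the ring, and protonation at C11 would give the tricyclic 2,12-diketone A1 with the lactone in place.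
- For: one step makes two rings and three stereocentres (C1, C10, C11), and A1 needs only two reductions and acylations.
- Against: A2 is itself a macrocycle carrying the full C7/C8/C9/C17 array and two trisubstituted enones of defined geometry, so the medium-ring problem is exchanged for a macrocyclisation. The enolate must react at its γ-carbon C1 to form a quaternary centre, while reaction at C13, loss of the γ-acetoxy group at C9 and retro-aldol opening of the β-hydroxy lactone compete under base. The configuration at C1, C10 and C11 rests only on the conformation of the macrocycle.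
- Comparison: this alternative is stronger on step economy in the ring-forming event. The chosen route offers instead stereocentres set one at a time in rigid six-membered rings, and a Z alkene and ten-membered ring that need no selective reaction.

**Alternative 2:** The lactone is cut at C7–C19 and C8–C17. Forward, chloro(methyl)ketene A5, made in the flask from 2-chloropropanoyl chloride A6 and a tertiary amine, would add (2+2) to the C7=C8 silyl enol ether A4 of an intact ring B. This would give the α-chlorocyclobutanone A3; oxygen insertion and dechlorination would follow.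
- For: ketene and enol ether polarity fixes the regiochemistry, and C8 and C17 are joined without a metal enolate next to an α-acyloxy ketone. On that point it is stronger than the chosen lactone closure.
- Against: A4 presupposes the ten-membered ring with its Z alkene, the hardest part of the target. Its enol ether is one half of a 2-silyloxy diene (C5=C6–C7=C8), which offers the ketene a (4+2) path. Enolisation of a C8 ketone must go towards C7 and not C9. Nothing controls the face on a flexible ten-membered ring. The peracid for oxygen insertion meets two alkenes, and C17 is still to be set in the dechlorination.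
- Comparison: more steps follow its key step; the chosen route closes the lactone last and addresses ring B directly.

**Alternative 3:** The C1–C2 bond is cut and ring B traced back to the thirteen-membered ether A8, in which oxygen links C13 to C2 and C2 carries a tributylstannyl group. Forward, an alkyllithium would exchange tin for lithium and the α-alkoxy carbanion would shift [2,3] across C14=C1. This would form C1–C2, move the alkene to C13=C14 and contract the ring to A7.
- For: the quaternary C1, the C2 carbinol and the C13=C14 alkene come from one suprafacial step with chirality passed from C13. In setting C1 and C2 together it is as strong as or stronger than the chosen route, which sets C2 late by ketone reduction.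
- Against: the shift must deliver carbon to a fully substituted alkene terminus inside ring A, the slowest case, where [1,2]-shift and elimination take over. A8 needs a macrocyclisation of its own and a configurationally defined α-alkoxystannane. The alkyllithium allows no ester, so A7 carries five different protecting or free oxygen functions that must then be exchanged one by one.
- Comparison: the chosen route uses no macrocyclisation and carries the C9 acetate and C12 butanoate through the key step.

Key step: step 20

**Remarks on the chemistry**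
- Locants C1–C20 are those of the target (C15 on C1, C16 on C5, C18 on C17, C20 on C11). For bi- and tricyclic intermediates, β is the face of rings A and D that carries the C15 methyl and α the opposite face.
- Assumption: in step 1 the catalyst is taken from the quinine series or, if the sense of induction requires it, from the pseudo-enantiomeric quinidine series, so that 3 is S.
- Assumption: acid bromide 34 is racemic, so 35–39 are pairs of epimers at the bromine-bearing carbon C17, which becomes trigonal in step 27.

## Route

Step 1
Reactants: 1 ethyl 2-methyl-3-oxopropanoate; 2 pent-1-en-3-one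
Product: 3 ethyl (2S)-2-formyl-2-methyl-5-oxoheptanoate
Conditions: 9-O-(9-phenanthryl)cupreine (10 mol %), CH2Cl2, −20 °C
Reagents that add atoms: none
Why: Organocatalytic enantioselective Michael addition of an α-substituted 1,3-dicarbonyl compound to a vinyl ketone; the bifunctional cinchona catalyst holds the enol of 1 at the quinuclidine nitrogen and the enone at the 6'-hydroxyl, so one enol face is attacked and the quaternary centre C1 is set by the catalyst.

Step 2
Reactants: 3 ethyl (2S)-2-formyl-2-methyl-5-oxoheptanoate
Product: 4 ethyl (1S)-1,3-dimethyl-4-oxocyclohex-2-ene-1-carboxylate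
Conditions: p-TsOH·H2O (10 mol %), toluene, reflux, Dean–Stark
Reagents that add atoms: none
Why: Intramolecular aldol condensation, the ring-closing half of a Robinson annulation; the formyl group has no α-hydrogen and only the ethyl ketone can enolise towards it, so the six-membered enone is the only condensation product and the quaternary centre is untouched.

Step 3
Reactants: 4 ethyl (1S)-1,3-dimethyl-4-oxocyclohex-2-ene-1-carboxylate; 5 vinylmagnesium bromide
Product: 7 ethyl (1S,2S,3R)-2-ethenyl-1,3-dimethyl-4-oxocyclohexane-1-carboxylate, via bromomagnesium enolate 6 (not isolated)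
Conditions: 5 (1.5 equiv), CuBr·SMe2 (20 mol %), THF, −78 → −40 °C; then AcOH, THF, −78 °C
Reagents that add atoms: none
Why: Copper-catalysed conjugate addition of a Grignard reagent: the vinyl group enters C10 axially and anti to the pseudoaxial ester on C1 (the ester, not the methyl, takes the pseudoaxial site), hence cis to the C15 methyl. Kinetic axial protonation of enolate 6 at C11, anti to the now pseudoaxial vinyl group, places H11 cis to H10 and the C20 methyl cis to the vinyl group.

Step 4
Reactants: 7 ethyl (1S,2S,3R)-2-ethenyl-1,3-dimethyl-4-oxocyclohexane-1-carboxylate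
Product: 9 ethyl (1S,5R,6S)-6-ethenyl-1,5-dimethyl-4-oxocyclohex-2-ene-1-carboxylate, via trimethylsilyl enol ether 8 (not isolated)
Conditions: LDA, THF, −78 °C; TMSCl; then Pd(OAc)2 (1.0 equiv), MeCN, rt
Reagents that add atoms: none
Why: Saegusa–Ito oxidation: LDA removes the less hindered C13 proton, so the kinetic silyl enol ether 8 forms without touching C11, and its palladium enolate loses the C14 hydride to give the C13=C14 enone.

Step 5
Reactants: 9 ethyl (1S,5R,6S)-6-ethenyl-1,5-dimethyl-4-oxocyclohex-2-ene-1-carboxylate
Product: 10 ethyl (1S,4S,5R,6S)-6-ethenyl-4-hydroxy-1,5-dimethylcyclohex-2-ene-1-carboxylate (12β alcohol)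
Conditions: LiAlH(Ot-Bu)3, THF, −78 → −30 °C
Reagents that add atoms: none
Why: 1,2-Reduction under steric approach control: in the favoured half-chair the C10 vinyl group is pseudoaxial on the β face, so the bulky hydride should attack C12 from the α face and give the 12β alcohol; the hindered ester is not reduced. This is the C12 epimer of the target on purpose, because the butanoate is introduced with inversion in step 17.

Step 6
Reactants: 10 ethyl (1S,4S,5R,6S)-6-ethenyl-4-hydroxy-1,5-dimethylcyclohex-2-ene-1-carboxylate
Product: 11 ethyl (1S,4S,5R,6S)-4-[(tert-butyldimethylsilyl)oxy]-6-ethenyl-1,5-dimethylcyclohex-2-ene-1-carboxylate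
Conditions: TBSOTf, 2,6-lutidine, CH2Cl2, −78 → 0 °C
Reagents that add atoms: tert-butyldimethylsilyl triflate, CC(C)(C)[Si](C)(C)OS(=O)(=O)C(F)(F)F
Why: Silylation of a hindered secondary alcohol; the ether shields O12 from the organometallic reagents and the peracid of steps 7 to 12.

Step 7
Reactants: 11 ethyl (1S,4S,5R,6S)-4-[(tert-butyldimethylsilyl)oxy]-6-ethenyl-1,5-dimethylcyclohex-2-ene-1-carboxylate
Product: 12 (1S,4S,5R,6S)-4-[(tert-butyldimethylsilyl)oxy]-6-ethenyl-N-methoxy-N,1,5-trimethylcyclohex-2-ene-1-carboxamide
Conditions: Me(MeO)NH·HCl, AlMe3, toluene, 0 → 80 °C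
Reagents that add atoms: N,O-dimethylhydroxylamine hydrochloride, CNOC.Cl
Why: Aminolysis of an ester by an aluminium amide to the N-methoxy-N-methylamide (Weinreb amide); the reagent is reactive enough for the neopentylic ester and leaves the silyl ether and the alkenes alone.

Step 8
Reactants: 12 (1S,4S,5R,6S)-4-[(tert-butyldimethylsilyl)oxy]-6-ethenyl-N-methoxy-N,1,5-trimethylcyclohex-2-ene-1-carboxamide; 13 allylmagnesium bromide
Product: 14 1-[(1S,4S,5R,6S)-4-[(tert-butyldimethylsilyl)oxy]-6-ethenyl-1,5-dimethylcyclohex-2-en-1-yl]but-3-en-1-one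
Conditions: 13 (1.5 equiv), THF, −78 °C; aq. NH4Cl, −78 → 0 °C
Reagents that add atoms: none
Why: Weinreb ketone synthesis: the N-methoxy-N-methylamide accepts one equivalent of the Grignard reagent only, and the cold, weakly acidic quench keeps the β,γ-unsaturated ketone from moving into conjugation.

Step 9
Reactants: 14 1-[(1S,4S,5R,6S)-4-[(tert-butyldimethylsilyl)oxy]-6-ethenyl-1,5-dimethylcyclohex-2-en-1-yl]but-3-en-1-one
Product: 15 trans-fused ring A/ring D ketone (C2 ketone; C8=C9 and C13=C14 alkenes; 10α-H; 11β-CH3; 12β-OTBS)
Conditions: second-generation Grubbs catalyst (H2IMes)(PCy3)Cl2Ru=CHPh (5 mol %), 1,4-benzoquinone (10 mol %), CH2Cl2, 40 °C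
Reagents that add atoms: none
Why: Ring-closing metathesis of the vinyl and allyl groups, which are trans on C10 and C1 and can both be pseudoequatorial, closes the trans-fused six-membered ring D with the C8=C9 alkene; benzoquinone suppresses isomerisation of the β,γ-enone by ruthenium hydrides.

Step 10
Reactants: 15 trans-fused ring A/ring D ketone
Product: 17 9α-hydroxy enone of rings A and D (C2 ketone; C7=C8; 9α-OH; 12β-OTBS), via 8α,9α-epoxy ketone 16 (not isolated)
Conditions: mCPBA, NaHCO3, CH2Cl2, 0 °C; then DBU (0.2 equiv), rt
Reagents that add atoms: 3-chloroperoxybenzoic acid, OOC(=O)c1cccc(Cl)c1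
Why: Epoxidation of the more accessible C8=C9 alkene from the α face, anti to the axial C15 methyl that is 1,3 to C9 (C13=C14 is flanked by the quaternary C1 and the silyloxy-bearing C12). Base then opens the β,γ-epoxy ketone 16 by E1cB elimination, so the C9 oxygen keeps its α configuration and the alkene moves to C7=C8.

Step 11
Reactants: 17 9α-hydroxy enone of rings A and D
Product: 18 7-iodo-9α-hydroxy enone of rings A and D
Conditions: I2, pyridine, CH2Cl2, rt
Reagents that add atoms: iodine, II
Why: α-Iodination of a cyclic enone by conjugate addition of pyridine, iodination of the enolate and elimination; only the ring D enone can react and the free alcohol is tolerated.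

Step 12
Reactants: 18 7-iodo-9α-hydroxy enone of rings A and D; 19 4-bromo-2-methylbut-1-ene
Product: 21 7-iodo-2β,9α-diol with the 3-methylbut-3-enyl chain α on C2 (C7=C8; 12β-OTBS), via 3-methylbut-3-enylmagnesium bromide 20 (not isolated)
Conditions: 19, Mg, THF, rt; then anhydrous CeCl3, THF, −78 °C, 18 (3 equiv of 20)
Reagents that add atoms: none
Why: CeCl3-promoted Grignard 1,2-addition to a hindered enone, which suppresses conjugate addition and halogen–metal exchange; one equivalent is spent on the C9 hydroxyl. The nucleophile attacks C2 from the α face, anti to the axial C15 methyl on the neighbouring quaternary C1, so the new tertiary hydroxyl is β.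

Step 13
Reactants: 21 7-iodo-2β,9α-diol; 22 tributyl(vinyl)stannane
Product: 23 7-ethenyl-2β,9α-diol (C7=C8 conjugated with the new vinyl group; butenyl chain on C2; 12β-OTBS)
Conditions: Pd2(dba)3 (5 mol %), AsPh3 (20 mol %), CuI (10 mol %), NMP, 50 °C
Reagents that add atoms: none
Why: Stille coupling of an alkenyl iodide with a vinylstannane under soft-ligand and copper co-catalysis, conditions suited to a hindered iodide next to a free tertiary alcohol.

Step 14
Reactants: 23 7-ethenyl-2β,9α-diol
Product: 24 tricyclic dienediol of rings A, D and E (C5=C6–C7=C8 diene; 2β-OH; 9α-OH; 12β-OTBS)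
Conditions: second-generation Grubbs catalyst (H2IMes)(PCy3)Cl2Ru=CHPh (10 mol %), toluene, 60 °C
Reagents that add atoms: none
Why: Ring-closing metathesis between the 1,1-disubstituted alkene of the side chain and the terminal alkene of the diene closes cyclohexene ring E; the new trisubstituted C5=C6 bond can only be cis within a six-membered ring, which is the Z geometry of the target.

Step 15
Reactants: 24 tricyclic dienediol of rings A, D and E
Product: 25 9α-acetate of 24 (2β-OH free; 12β-OTBS)
Conditions: Ac2O, pyridine, DMAP (cat.), CH2Cl2, 0 °C → rt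
Reagents that add atoms: acetic anhydride, CC(=O)OC(C)=O
Why: Acetylation of the secondary allylic C9 hydroxyl; the tertiary C2 hydroxyl does not react. The acetate also removes the C9 hydroxyl as a competing directing group for step 18.

Step 16
Reactants: 25 9α-acetate of 24
Product: 26 12β-alcohol (9α-OAc; 2β-OH)
Conditions: TBAF, AcOH, THF, rt → 40 °C
Reagents that add atoms: none
Why: Fluoride cleavage of the silyl ether, buffered with acetic acid so that the allylic acetate neither migrates nor is cleaved.

Step 17
Reactants: 26 12β-alcohol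
Product: 27 12α-butanoate (9α-OAc; 2β-OH; C5=C6–C7=C8 diene)
Conditions: PPh3, DIAD, butanoic acid, toluene, 0 °C → rt
Reagents that add atoms: butanoic acid, CCCC(=O)O
Why: Mitsunobu esterification: the carboxylate displaces the activated equatorial 12β oxygen from the open α face, anti to the axial C20 methyl, and gives the 12α butanoate with inversion. The SN2' position C14 is neopentylic and the tertiary C2 hydroxyl is not activated.

Step 18
Reactants: 27 12α-butanoate
Product: 29 2β,7β,8β-triol (9α-OAc; 12α-butanoate; C5=C6 in ring E), via cyclic osmate ester 28 (not isolated)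
Conditions: OsO4 (1.05 equiv), TMEDA (1.1 equiv), CH2Cl2, −78 °C; then aq. NaHSO3, THF, rt
Reagents that add atoms: osmium tetroxide, O=[Os](=O)(=O)=O
Why: Hydrogen-bond-directed dihydroxylation: the OsO4·TMEDA complex is held by the tertiary C2 hydroxyl and delivered to the adjacent C7=C8 alkene on the same (β) face, which is also anti to the allylic C9 acetate; the homoallylic C5=C6 and the hindered C13=C14 alkenes should not be reached. Both new C–O bonds form syn to the C2 hydroxyl, which gives the cis-2,7-diol that step 20 needs.

Step 19
Reactants: 29 2β,7β,8β-triol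
Product: 30 tricyclic cis-2β,7β-diol with 8β-OSiEt3, 9α-OAc and 12α-butanoate (precursor of the key step)
Conditions: TESCl, imidazole, DMF, 0 °C
Reagents that add atoms: chlorotriethylsilane, CC[Si](Cl)(CC)CC
Why: Silylation of the only secondary hydroxyl while the two tertiary hydroxyls stay free; the C2/C7 pair is then the only vicinal diol.

Step 20
Reactants: 30 tricyclic cis-2β,7β-diol
Product: 32 ring A/ring B bicycle with C2 ketone and (5Z)-en-7-one (8-OSiEt3; 9-OAc; 12-butanoate), via cyclic plumbate diester 31 (not isolated)
Conditions: Pb(OAc)4 (1.1 equiv), pyridine (3 equiv), CH2Cl2, 0 °C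
Reagents that add atoms: none
Why: Criegee glycol cleavage: the two tertiary hydroxyls displace two acetates from tetravalent lead to give the five-membered cyclic diester 31, which breaks down in one concerted two-electron step in which the C2–C7 σ bond is cut, both C–O bonds become carbonyls and divalent lead diacetate leaves. The closest known reaction is the lead tetraacetate cleavage of ring-fusion cis-1,2-diols of bicyclo[4.4.0]decanes to cyclodecane-1,6-diones. Ring B is not closed by bond formation: it is set free when the bond shared by rings D and E is cut, so the ten-membered ring is the periphery of the former decalin and no end-to-end cyclisation takes place. No stereocentre is created (C2 and C7 become trigonal), and C5=C6 is Z because the alkene was cis inside ring E. The step needs chemoselectivity for the glycol and a cis diol: the O–C2–C7–O dihedral angle of about 60° in the cis-fused system allows the cyclic ester, the C8 oxygen is capped as its silyl ether so that the C7–C8 bond cannot be cleaved, and esters and alkenes do not react with Pb(OAc)4 at 0 °C. Pyridine buffers the acetic acid, so that the 1,6-diketone, which is prone to transannular aldol reaction, is not exposed to acid.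

Step 21
Reactants: 32 ring A/ring B bicycle with C2 ketone and (5Z)-en-7-one
Product: 33 (7S)-allylic alcohol (C2 ketone kept; other centres as in 32)
Conditions: NaBH4, CeCl3·7H2O, MeOH, −78 °C
Reagents that add atoms: none
Why: Luche reduction: it is 1,2-selective for the enone, and the C7 carbonyl reacts before the C2 ketone, which sits next to the quaternary C1. Felkin–Anh control by the C8 silyloxy group (C–O bond anti to the incoming hydride, which passes the C8 hydrogen) places the C7 and C8 oxygens syn in the extended chain, which is the 7S alcohol.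

Step 22
Reactants: 33 (7S)-allylic alcohol; 34 2-bromopropanoyl bromide
Product: 35 7-O-(2-bromopropanoyl) ester (C2 ketone; 8-OSiEt3)
Conditions: 34, pyridine, DMAP (cat.), CH2Cl2, −20 °C
Reagents that add atoms: none
Why: Acylation of the secondary allylic alcohol by an acid bromide; the acyl group brings C17, C18 and C19 of the lactone and marks O7 while the C2 oxygen is still a ketone.

Step 23
Reactants: 35 7-O-(2-bromopropanoyl) ester
Product: 36 (2R)-alcohol (7-O-bromopropanoyl; 8-OSiEt3)
Conditions: (S)-2-methyl-CBS-oxazaborolidine (0.5 equiv), catecholborane, toluene, −78 → −40 °C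
Reagents that add atoms: none
Why: Corey–Bakshi–Shibata reduction: the ketone has a tertiary alkyl flank (C1) and a methylene flank (C3), the pattern the catalyst differentiates best, and the S catalyst should deliver hydride to give the 2R alcohol; catecholborane leaves alkenes, esters and the bromide untouched. Felkin–Anh attack anti to the C1–C10 ring bond points the same way.

Step 24
Reactants: 36 (2R)-alcohol
Product: 37 2-acetate (2R; 7-O-bromopropanoyl; 8-OSiEt3; 9-OAc; 12-butanoate)
Conditions: Ac2O, Et3N, DMAP, CH2Cl2, rt
Reagents that add atoms: acetic anhydride, CC(=O)OC(C)=O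
Why: Acetylation of the hindered secondary C2 alcohol under nucleophilic catalysis; no other free hydroxyl is present.

Step 25
Reactants: 37 2-acetate
Product: 38 8-alcohol (C8 configuration as in 30)
Conditions: HF·pyridine, pyridine, THF, 0 °C
Reagents that add atoms: none
Why: Selective cleavage of the triethylsilyl ether; esters, the alkyl bromide and the alkenes are stable to buffered HF.

Step 26
Reactants: 38 8-alcohol
Product: 39 8-ketone (7-O-bromopropanoyl; 2,9-diacetate; 12-butanoate)
Conditions: Dess–Martin periodinane, NaHCO3, CH2Cl2, 0 °C → rt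
Reagents that add atoms: none
Why: Oxidation of the secondary alcohol to the ketone under neutral, buffered conditions, which avoid epimerisation at C7 and C9 of the α,α'-bis(acyloxy) ketone.

Step 27
Reactants: 39 8-ketone
Product: 41 CNP0211702.1 (1S,2R,7S,8S,9R,10S,11R,12R,17R), via samarium enolate 40 (not isolated)
Conditions: SmI2 (2.2 equiv, slow addition), THF, −78 °C; aq. NH4Cl
Reagents that add atoms: none
Why: SmI2-promoted intramolecular Reformatsky reaction: the C–Br bond is reduced first, so only the propanoate enolate 40 forms, which a base could not achieve beside three other enolisable esters. Trivalent samarium bridges the enolate and ketone oxygens, and the enolate can reach the C8 carbonyl only on the face that keeps the C6–C7–C8–C9 ring torsion anti, which makes the new hydroxyl trans to H7 (8S). The Z enolate in this chelated transition state should place the C18 methyl cis to the new hydroxyl (17R).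

## Compound list

1 | ethyl 2-methyl-3-oxopropanoate | CCOC(=O)C(C)C=O | starting material
2 | pent-1-en-3-one | CCC(=O)C=C | starting material
3 | ethyl (2S)-2-formyl-2-methyl-5-oxoheptanoate | CCC(=O)CC[C@@](C(=O)OCC)(C)C=O | intermediate
4 | ethyl (1S)-1,3-dimethyl-4-oxocyclohex-2-ene-1-carboxylate | O=C1CC[C@@](C(=O)OCC)(C)C=C1C | intermediate
5 | vinylmagnesium bromide | C=C[Mg]Br | starting material
6 | bromomagnesium enolate (C11=C12) formed from 4 and 5 | Br[Mg]OC1=C(C)[C@H](C=C)[C@@](C)(C(=O)OCC)CC1 | intermediate
7 | ethyl (1S,2S,3R)-2-ethenyl-1,3-dimethyl-4-oxocyclohexane-1-carboxylate | O=C1CC[C@@](C(=O)OCC)(C)[C@H]([C@H]1C)C=C | intermediate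
8 | ethyl (1S,2S,3R)-2-ethenyl-1,3-dimethyl-4-(trimethylsilyloxy)cyclohex-4-ene-1-carboxylate | C[Si](C)(C)OC1=CC[C@@](C(=O)OCC)(C)[C@H]([C@H]1C)C=C | intermediate
9 | ethyl (1S,5R,6S)-6-ethenyl-1,5-dimethyl-4-oxocyclohex-2-ene-1-carboxylate | O=C1C=C[C@@](C(=O)OCC)(C)[C@H]([C@H]1C)C=C | intermediate
10 | ethyl (1S,4S,5R,6S)-6-ethenyl-4-hydroxy-1,5-dimethylcyclohex-2-ene-1-carboxylate | O[C@H]1C=C[C@@](C(=O)OCC)(C)[C@H]([C@H]1C)C=C | intermediate
11 | ethyl (1S,4S,5R,6S)-4-[(tert-butyldimethylsilyl)oxy]-6-ethenyl-1,5-dimethylcyclohex-2-ene-1-carboxylate | CC(C)(C)[Si](C)(C)O[C@H]1C=C[C@@](C(=O)OCC)(C)[C@H]([C@H]1C)C=C | intermediate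
12 | (1S,4S,5R,6S)-4-[(tert-butyldimethylsilyl)oxy]-6-ethenyl-N-methoxy-N,1,5-trimethylcyclohex-2-ene-1-carboxamide | CC(C)(C)[Si](C)(C)O[C@H]1C=C[C@@](C(=O)N(C)OC)(C)[C@H]([C@H]1C)C=C | intermediate
13 | allylmagnesium bromide | C=CC[Mg]Br | starting material
14 | 1-[(1S,4S,5R,6S)-4-[(tert-butyldimethylsilyl)oxy]-6-ethenyl-1,5-dimethylcyclohex-2-en-1-yl]but-3-en-1-one | CC(C)(C)[Si](C)(C)O[C@H]1C=C[C@@](C(=O)CC=C)(C)[C@H]([C@H]1C)C=C | intermediate
15 | trans-fused ring A/ring D ketone (C2 ketone; C8=C9; C13=C14; 12β-OTBS) | CC(C)(C)[Si](C)(C)O[C@H]1C=C[C@@]2(C)[C@H]([C@H]1C)C=CCC2=O | intermediate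
16 | 8α,9α-epoxide of 15 | CC(C)(C)[Si](C)(C)O[C@H]1C=C[C@@]2(C)[C@H]([C@H]1C)[C@H]3O[C@H]3CC2=O | intermediate
17 | 9α-hydroxy enone of rings A and D (C2 ketone; C7=C8) | CC(C)(C)[Si](C)(C)O[C@H]1C=C[C@@]2(C)[C@H]([C@H]1C)[C@@H](O)C=CC2=O | intermediate
18 | 7-iodo-9α-hydroxy enone of rings A and D | CC(C)(C)[Si](C)(C)O[C@H]1C=C[C@@]2(C)[C@H]([C@H]1C)[C@@H](O)C=C(I)C2=O | intermediate
19 | 4-bromo-2-methylbut-1-ene | CC(=C)CCBr | starting material
20 | 3-methylbut-3-enylmagnesium bromide | CC(=C)CC[Mg]Br | intermediate
21 | 7-iodo-2β,9α-diol with α-(3-methylbut-3-enyl) on C2 | CC(C)(C)[Si](C)(C)O[C@H]1C=C[C@@]2(C)[C@H]([C@H]1C)[C@@H](O)C=C(I)[C@@]2(O)CCC(C)=C | intermediate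
22 | tributyl(vinyl)stannane | C=C[Sn](CCCC)(CCCC)CCCC | starting material
23 | 7-ethenyl-2β,9α-diol with α-(3-methylbut-3-enyl) on C2 | CC(C)(C)[Si](C)(C)O[C@H]1C=C[C@@]2(C)[C@H]([C@H]1C)[C@@H](O)C=C(C=C)[C@@]2(O)CCC(C)=C | intermediate
24 | tricyclic dienediol of rings A, D and E (2β-OH; 9α-OH; 12β-OTBS) | CC(C)(C)[Si](C)(C)O[C@H]1C=C[C@@]2(C)[C@H]([C@H]1C)[C@@H](O)C=C3C=C(C)CC[C@@]23O | intermediate
25 | 9α-acetate of 24 | CC(C)(C)[Si](C)(C)O[C@H]1C=C[C@@]2(C)[C@H]([C@H]1C)[C@@H](OC(C)=O)C=C3C=C(C)CC[C@@]23O | intermediate
26 | 12β-alcohol (9α-OAc; 2β-OH) | O[C@H]1C=C[C@@]2(C)[C@H]([C@H]1C)[C@@H](OC(C)=O)C=C3C=C(C)CC[C@@]23O | intermediate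
27 | 12α-butanoate (9α-OAc; 2β-OH; diene) | CCCC(=O)O[C@@H]1C=C[C@@]2(C)[C@H]([C@H]1C)[C@@H](OC(C)=O)C=C3C=C(C)CC[C@@]23O | intermediate
28 | cyclic osmate ester (hexavalent osmium, TMEDA-bound) on O7 and O8 | CCCC(=O)O[C@@H]1C=C[C@@]2(C)[C@H]([C@H]1C)[C@@H](OC(C)=O)[C@H](O4)[C@@]3(O[Os-2]4(=O)(=O)([N+](C)(C)CC5)[N+]5(C)C)C=C(C)CC[C@@]23O | intermediate
29 | 2β,7β,8β-triol (9α-OAc; 12α-butanoate) | CCCC(=O)O[C@@H]1C=C[C@@]2(C)[C@H]([C@H]1C)[C@@H](OC(C)=O)[C@H](O)[C@@]3(O)C=C(C)CC[C@@]23O | intermediate
30 | tricyclic cis-2β,7β-diol with 8β-OSiEt3, 9α-OAc, 12α-butanoate | CCCC(=O)O[C@@H]1C=C[C@@]2(C)[C@H]([C@H]1C)[C@@H](OC(C)=O)[C@H](O[Si](CC)(CC)CC)[C@@]3(O)C=C(C)CC[C@@]23O | intermediate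
31 | cyclic diester of tetravalent lead on O2 and O7 | CCCC(=O)O[C@@H]1C=C[C@@]2(C)[C@H]([C@H]1C)[C@@H](OC(C)=O)[C@H](O[Si](CC)(CC)CC)[C@@]3(O4)C=C(C)CC[C@@]23O[Pb]4(OC(C)=O)OC(C)=O | intermediate
32 | ring A/ring B bicycle with C2 ketone and (5Z)-en-7-one | CCCC(=O)O[C@@H]1C=C[C@@]2(C)[C@H]([C@H]1C)[C@@H](OC(C)=O)[C@H](O[Si](CC)(CC)CC)C(=O)/C=C(/C)CCC2=O | intermediate
33 | (7S)-allylic alcohol of 32 | CCCC(=O)O[C@@H]1C=C[C@@]2(C)[C@H]([C@H]1C)[C@@H](OC(C)=O)[C@H](O[Si](CC)(CC)CC)[C@@H](O)/C=C(/C)CCC2=O | intermediate
34 | 2-bromopropanoyl bromide | CC(Br)C(=O)Br | starting material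
35 | 7-O-(2-bromopropanoyl) ester of 33 | CCCC(=O)O[C@@H]1C=C[C@@]2(C)[C@H]([C@H]1C)[C@@H](OC(C)=O)[C@H](O[Si](CC)(CC)CC)[C@@H](OC(=O)C(C)Br)/C=C(/C)CCC2=O | intermediate
36 | (2R)-alcohol | CCCC(=O)O[C@@H]1C=C[C@@]2(C)[C@H]([C@H]1C)[C@@H](OC(C)=O)[C@H](O[Si](CC)(CC)CC)[C@@H](OC(=O)C(C)Br)/C=C(/C)CC[C@H]2O | intermediate
37 | 2-acetate | CCCC(=O)O[C@@H]1C=C[C@@]2(C)[C@H]([C@H]1C)[C@@H](OC(C)=O)[C@H](O[Si](CC)(CC)CC)[C@@H](OC(=O)C(C)Br)/C=C(/C)CC[C@H]2OC(C)=O | intermediate
38 | 8-alcohol | CCCC(=O)O[C@@H]1C=C[C@@]2(C)[C@H]([C@H]1C)[C@@H](OC(C)=O)[C@H](O)[C@@H](OC(=O)C(C)Br)/C=C(/C)CC[C@H]2OC(C)=O | intermediate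
39 | 8-ketone | CCCC(=O)O[C@@H]1C=C[C@@]2(C)[C@H]([C@H]1C)[C@@H](OC(C)=O)C(=O)[C@@H](OC(=O)C(C)Br)/C=C(/C)CC[C@H]2OC(C)=O | intermediate
40 | trivalent samarium enolate of the O7 propanoate | CCCC(=O)O[C@@H]1C=C[C@@]2(C)[C@H]([C@H]1C)[C@@H](OC(C)=O)C(=O)[C@@H](O/C(O[Sm](I)I)=C/C)/C=C(/C)CC[C@H]2OC(C)=O | intermediate
41 | CNP0211702.1, (1S,2R,7S,8S,9R,10S,11R,12R,17R) | CCCC(=O)O[C@@H]1C=C[C@@]2(C)[C@H]([C@H]1C)[C@@H](OC(C)=O)[C@@]1(O)[C@H](/C=C(/C)CC[C@H]2OC(C)=O)OC(=O)[C@@H]1C | target

## Step count and least certain steps

Total: 27 steps. Longest linear sequence: 27 steps (from 1 and 2 to 41); 5, 13, 19, 22 and 34 are commercial reagents added along this line.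

**Step 20 (key step).** The cyclic ester may form slowly at the crowded ditertiary diol (C2 next to the quaternary C1; the C7 hydroxyl syn-axial to the C15 methyl). Once the 1,6-diketone is free, lead salts can promote transannular aldol reaction or Z to E isomerisation of the enone. Fallback: from 30, break the same bond by a radical path. PhI(OAc)2 and I2 under visible light convert the C2 hydroxyl into a hypoiodite, the alkoxyl radical fragments the C2–C7 bond, and the resulting α-hydroxy allylic radical at C7 is oxidised to the ketone, which returns to 32 without a new isolated compound.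

**Step 3.** Methyl and ester on C1 differ little in size, so facial selectivity of the vinyl addition may be poor. The two C11 epimers are close in energy, so any loss of kinetic control in the protonation gives a mixture. Fallback: from 4, replace substrate control by catalyst control, a copper-catalysed asymmetric conjugate addition of 5 with a chiral ferrocenyl diphosphine, with the enolate trapped by chlorotrimethylsilane as the trimethylsilyl enol ether F1. This is isolated, converted with MeLi into the lithium enolate and protonated at −78 °C by a hindered proton donor, returning to 7.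

**Step 5.** Both faces of the C12 carbonyl are flanked by a pseudoaxial group (vinyl on the β face, ester across the ring on the α face), so facial selectivity may be low or reversed. Fallback: from 9, if the 12α alcohol F2 forms, invert it by Mitsunobu reaction with 4-nitrobenzoic acid to the 12β 4-nitrobenzoate F3 and cleave this with K2CO3 in MeOH, returning to 10.

**Step 21.** The conformation of the ten-membered ring may override Felkin–Anh control and give the 7R alcohol; the silyl group may also migrate from O8 to the new alkoxide. Fallback: from 32, if the (7R)-alcohol F4 is obtained, esterify it with 2-bromopropanoic acid under Mitsunobu conditions, which inverts C7 and gives 35 directly.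

**Step 27.** SmI2 may reduce the α-acyloxy ketone (loss of the C9 acetate or of the O7 ester) in competition with the C–Br bond, and the enolate geometry may not give the 17R configuration. Fallback: from 37, eliminate HBr with DBU to the 7-O-acrylate F5, remove the silyl group with HF·pyridine to the acrylate alcohol F6 and oxidise with Dess–Martin periodinane to the acrylate ketone F7. A copper hydride reductive aldol cyclisation with [(Ph3P)CuH]6 then generates the propanoate enolate by conjugate reduction, without a single-electron reductant, and closes the lactone to 41.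

## Further compounds

F0 | step 20 | none | none
F1 | step 3 | ethyl (1S,2S)-2-ethenyl-1,3-dimethyl-4-(trimethylsilyloxy)cyclohex-3-ene-1-carboxylate | C[Si](C)(C)OC1=C(C)[C@H](C=C)[C@@](C)(C(=O)OCC)CC1
F2 | step 5 | ethyl (1S,4R,5R,6S)-6-ethenyl-4-hydroxy-1,5-dimethylcyclohex-2-ene-1-carboxylate (12α alcohol) | O[C@@H]1C=C[C@@](C(=O)OCC)(C)[C@H]([C@H]1C)C=C
F3 | step 5 | 12β 4-nitrobenzoate of 10 | O=C(O[C@H]1C=C[C@@](C(=O)OCC)(C)[C@H]([C@H]1C)C=C)c1ccc(cc1)[N+](=O)[O-]
F4 | step 21 | (7R)-alcohol, C7 epimer of 33 | CCCC(=O)O[C@@H]1C=C[C@@]2(C)[C@H]([C@H]1C)[C@@H](OC(C)=O)[C@H](O[Si](CC)(CC)CC)[C@H](O)/C=C(/C)CCC2=O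
F5 | step 27 | 7-O-acrylate with 8-OSiEt3 | CCCC(=O)O[C@@H]1C=C[C@@]2(C)[C@H]([C@H]1C)[C@@H](OC(C)=O)[C@H](O[Si](CC)(CC)CC)[C@@H](OC(=O)C=C)/C=C(/C)CC[C@H]2OC(C)=O
F6 | step 27 | 7-O-acrylate 8-alcohol | CCCC(=O)O[C@@H]1C=C[C@@]2(C)[C@H]([C@H]1C)[C@@H](OC(C)=O)[C@H](O)[C@@H](OC(=O)C=C)/C=C(/C)CC[C@H]2OC(C)=O
F7 | step 27 | 7-O-acrylate 8-ketone | CCCC(=O)O[C@@H]1C=C[C@@]2(C)[C@H]([C@H]1C)[C@@H](OC(C)=O)C(=O)[C@@H](OC(=O)C=C)/C=C(/C)CC[C@H]2OC(C)=O
A1 | alternative 1 | tricyclic 2,12-diketone with lactone | O=C1C=C[C@@]2(C)[C@H]([C@H]1C)[C@@H](OC(C)=O)[C@@]1(O)[C@H](/C=C(/C)CCC2=O)OC(=O)[C@@H]1C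
A2 | alternative 1 | fourteen-membered enedione with fused lactone | O=C1C/C=C(\C)C(=O)CC/C(C)=C\[C@@H]2OC(=O)[C@H](C)[C@@]2(O)[C@H](OC(C)=O)/C=C1\C
A3 | alternative 2 | α-chlorocyclobutanone fused at C7–C8 | CCCC(=O)O[C@@H]1C=C[C@@]2(C)[C@H]([C@H]1C)[C@@H](OC(C)=O)[C@@]1(O[Si](C)(C)C(C)(C)C)[C@H](/C=C(/C)CC[C@H]2OC(C)=O)C(=O)[C@@]1(C)Cl
A4 | alternative 2 | C7=C8 tert-butyldimethylsilyl enol ether of ring B | CCCC(=O)O[C@@H]1C=C[C@@]2(C)[C@H]([C@H]1C)[C@@H](OC(C)=O)C(O[Si](C)(C)C(C)(C)C)=C/C=C(/C)CC[C@H]2OC(C)=O
A5 | alternative 2 | chloro(methyl)ketene | CC(Cl)=C=O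
A6 | alternative 2 | 2-chloropropanoyl chloride | CC(Cl)C(Cl)=O
A7 | alternative 3 | ring A/ring B bicycle with quaternary C1 and free C2 hydroxyl | COc1ccc(cc1)CO[C@@H]1C=C[C@@]2(C)[C@H]([C@H]1C)[C@@H](O[Si](C)(C)C(C)(C)C)C3(OCCO3)[C@@H](O[Si](CC)(CC)CC)/C=C(/C)CC[C@H]2O
A8 | alternative 3 | thirteen-membered C13–O–C2 ether with tributylstannyl on C2 | COc1ccc(cc1)CO[C@@H]1[C@H](O2)C=C(C)[C@H]([C@H]1C)[C@@H](O[Si](C)(C)C(C)(C)C)C3(OCCO3)[C@@H](O[Si](CC)(CC)CC)/C=C(/C)CCC2[Sn](CCCC)(CCCC)CCCC
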